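**Plan**
- **Cuts:** the C8 ester; the lactone at C11–C12 and C12–O6 (CO inserted into a C11 vinyl iodide); C6–C7, with O–C13 restored (retro-[2,3]-Wittig), which gives a thirteen-membered C6–O–C13 ether. Then O–C6 (Williamson), O–C3 (furanone), C1–C2, C3–C4 and C7–C8.
- **Enabling feature:** in the ten-membered carbocycle, C6 (oxygen-bearing, allylic to C4=C5) and C7 (bearing the C11=C13 methylene) form a homoallylic alcohol with a 2-substituted allyl unit. C6–H is also the ε-position of the furanone dienone (C1=O, C2=C3, C4=C5), so it is the acidic site.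
- **Forward order:** two Z-iodoalkenes are made, C4=C5 from but-2-yne-1,4-diol and C7=C11 from a citramalate ynone. A temporary O8–C1 butyrolactone is opened by the C2 acetylide. The rings then arise as furanone (Au), thirteen-membered ether, ten-membered carbocycle (ring contraction), α-methylene-γ-lactone (Pd/CO).
- **Stereochemistry:** C10 comes from (S)-citramalic acid, C8 from a CBS reduction, C6 and C7 from the key step, and C2′ from (R)-2-methylbutanoic acid. Both alkene geometries come from anti additions to alkynes.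
- **Spectator groups in the key step:** C11 carries iodine, so C12 enters afterwards as CO. O15 is carried as its alkoxide, so it cannot be eliminated from the C6 anion.

Key step: step 17

Remark: atom labels follow the germacrane numbering of the target. C1 is the ketone, C2=C3 the furanone alkene, C4=C5 carries C15 on C4, C6 is the lactone carbinol, C8 the ester carbinol, C10 carries the C14 methyl, C11=C13 is the methylene and C12 the lactone carbonyl. PMB = 4-methoxybenzyl.

**Step 1**
Reactants: 1 but-2-yne-1,4-diol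
Product: 2 4-[(4-methoxybenzyl)oxy]but-2-yn-1-ol
Conditions: NaH (1 equiv), PMBCl (1 equiv), TBAI (cat.), 1 (3 equiv), THF/DMF, 0 °C to rt
Reagents that add atoms: 4-methoxybenzyl chloride, COc1ccc(CCl)cc1
Why: Williamson etherification; the excess of the symmetrical diol should hold the alkylation at the mono-ether.

**Step 2**
Reactants: 2 4-[(4-methoxybenzyl)oxy]but-2-yn-1-ol
Product: 3 (Z)-3-iodo-4-[(4-methoxybenzyl)oxy]but-2-en-1-ol (iodine cis to CH2OH)
Conditions: Red-Al, THF, 0 °C to rt; EtOAc; I2, −78 to 0 °C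
Reagents that add atoms: iodine, II
Why: Hydroxyl-directed trans-hydroalumination of the propargylic alcohol puts aluminium on the distal alkyne carbon (C4) cis to C6, and iodinolysis with retention should give the Z-iodide, which fixes the C4=C5 geometry of the target.

**Step 3**
Reactants: 3 (Z)-3-iodo-4-[(4-methoxybenzyl)oxy]but-2-en-1-ol
Product: 4 (Z)-triethyl({3-iodo-4-[(4-methoxybenzyl)oxy]but-2-en-1-yl}oxy)silane
Conditions: TESCl, imidazole, CH2Cl2, 0 °C
Reagents that add atoms: chlorotriethylsilane, CC[Si](Cl)(CC)CC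
Why: Standard silylation of a primary alcohol; the O6 TES ether is the most labile group of the later set and can be removed first.

**Step 4**
Reactants: 4 (Z)-triethyl({3-iodo-4-[(4-methoxybenzyl)oxy]but-2-en-1-yl}oxy)silane
Product: 5 (E)-triethyl[(3-{[(4-methoxybenzyl)oxy]methyl}pent-2-en-4-yn-1-yl)oxy]silane (ethynyl cis to CH2OTES; C2–C6 and C15)
Conditions: HC≡CMgBr, ZnBr2, THF; Pd(PPh3)4 (5 mol %), rt
Reagents that add atoms: ethynylmagnesium bromide, C#C[Mg]Br
Why: Negishi coupling of an alkenyl iodide with ethynylzinc bromide proceeds with retention and gives the terminal enyne directly, without an alkyne protecting group.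

**Step 5**
Reactants: 6 prop-2-yn-1-ol
Product: 7 1-methoxy-4-[(prop-2-yn-1-yloxy)methyl]benzene (PMB propargyl ether; C7, C11, C13)
Conditions: NaH, PMBCl, TBAI (cat.), THF, 0 °C to rt
Reagents that add atoms: 4-methoxybenzyl chloride, COc1ccc(CCl)cc1
Why: Williamson etherification of a primary alkoxide with a benzylic chloride.

**Step 6**
Reactants: 8 (S)-citramalic acid
Product: 9 [(4S)-2,2,4-trimethyl-5-oxo-1,3-dioxolan-4-yl]acetic acid
Conditions: 2,2-dimethoxypropane, PPTS (cat.), CH2Cl2, rt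
Reagents that add atoms: 2,2-dimethoxypropane, COC(C)(C)OC
Why: Acid-catalysed acetal exchange ties the α-hydroxy acid (O10, C1) into a 1,3-dioxolan-4-one, the usual differentiation of the two carboxyl groups of malic-type acids, and leaves the C8 acid free with C10 untouched.

**Step 7**
Reactants: 9 [(4S)-2,2,4-trimethyl-5-oxo-1,3-dioxolan-4-yl]acetic acid; 7 PMB propargyl ether
Product: 12 (5S)-5-{5-[(4-methoxybenzyl)oxy]-2-oxopent-3-yn-1-yl}-2,2,5-trimethyl-1,3-dioxolan-4-one, via [(4S)-2,2,4-trimethyl-5-oxo-1,3-dioxolan-4-yl]acetyl chloride 10 (not isolated), via {3-[(4-methoxybenzyl)oxy]prop-1-yn-1-yl}zinc bromide 11 (not isolated)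
Conditions: 9, (COCl)2, DMF (cat.), CH2Cl2, 0 °C to rt, evaporate; 7, n-BuLi, THF, −78 °C, then ZnBr2, 0 °C; combine, Pd(PPh3)4 (5 mol %), THF, 0 °C to rt
Reagents that add atoms: none
Why: Negishi acylation (acid chloride plus alkynylzinc, Pd(0)) forms C7–C8 under non-basic conditions, so neither the dioxolanone carbonyl nor the β-oxygen at C10 is at risk.

**Step 8**
Reactants: 12 (5S)-5-{5-[(4-methoxybenzyl)oxy]-2-oxopent-3-yn-1-yl}-2,2,5-trimethyl-1,3-dioxolan-4-one
Product: 13 (5S)-5-{(3Z)-4-iodo-5-[(4-methoxybenzyl)oxy]-2-oxopent-3-en-1-yl}-2,2,5-trimethyl-1,3-dioxolan-4-one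
Conditions: NaI, AcOH, rt, dark
Reagents that add atoms: sodium iodide, [Na+].[I-]
Why: Conjugate anti hydroiodination of an ynone puts iodine on the β-carbon C11 cis to the C8 carbonyl (Z), which places C8 trans to C13 as the ring contraction requires.

**Step 9**
Reactants: 13 (5S)-5-{(3Z)-4-iodo-5-[(4-methoxybenzyl)oxy]-2-oxopent-3-en-1-yl}-2,2,5-trimethyl-1,3-dioxolan-4-one
Product: 15 (3S,5R)-3-hydroxy-5-{(1Z)-2-iodo-3-[(4-methoxybenzyl)oxy]prop-1-en-1-yl}-3-methyloxolan-2-one, via (5S)-5-{(2R,3Z)-2-hydroxy-4-iodo-5-[(4-methoxybenzyl)oxy]pent-3-en-1-yl}-2,2,5-trimethyl-1,3-dioxolan-4-one 14 (not isolated)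
Conditions: (S)-Me-CBS (0.3 equiv), BH3·SMe2, THF, −30 °C; MeOH; then CSA (cat.), CH2Cl2, rt
Reagents that add atoms: none
Why: CBS reduction with the iodoalkenyl group as the large substituent should set 8R with the (S)-catalyst, and acid-catalysed transacylation then lets O8 displace acetone from the dioxolanone, so that O8 and C1 protect each other as a γ-lactone.

**Step 10**
Reactants: 15 (3S,5R)-3-hydroxy-5-{(1Z)-2-iodo-3-[(4-methoxybenzyl)oxy]prop-1-en-1-yl}-3-methyloxolan-2-one; 5 (E)-triethyl[(3-{[(4-methoxybenzyl)oxy]methyl}pent-2-en-4-yn-1-yl)oxy]silane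
Product: 17 (2E,7S,9R,10Z)-7,9-dihydroxy-11-iodo-12-[(4-methoxybenzyl)oxy]-3-{[(4-methoxybenzyl)oxy]methyl}-7-methyl-1-[(triethylsilyl)oxy]dodeca-2,10-dien-4-yn-6-one, via the lithium acetylide of 5 16 (not isolated)
Conditions: 5, n-BuLi, THF, −78 °C; 15, LiHMDS (1 equiv), THF, −78 °C; combine, −78 to −40 °C; AcOH
Reagents that add atoms: none
Why: Addition of a lithium acetylide to a γ-lactone stops at the ynone stage because the tetrahedral alkoxide survives at low temperature; the lactone has no α-hydrogen, and prior deprotonation of the tertiary OH saves acetylide.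

**Step 11**
Reactants: 17 (2E,7S,9R,10Z)-7,9-dihydroxy-11-iodo-12-[(4-methoxybenzyl)oxy]-3-{[(4-methoxybenzyl)oxy]methyl}-7-methyl-1-[(triethylsilyl)oxy]dodeca-2,10-dien-4-yn-6-one
Product: 18 (2E,7S,9R,10Z)-9-[(tert-butyldimethylsilyl)oxy]-7-hydroxy-11-iodo-12-[(4-methoxybenzyl)oxy]-3-{[(4-methoxybenzyl)oxy]methyl}-7-methyl-1-[(triethylsilyl)oxy]dodeca-2,10-dien-4-yn-6-one
Conditions: TBSCl, imidazole, DMF, 0 °C to rt
Reagents that add atoms: tert-butyldimethylsilyl chloride, CC(C)(C)[Si](C)(C)Cl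
Why: Silylation discriminates the secondary allylic O8–H from the tertiary O10–H on steric grounds; TBS is chosen because it must not migrate to the C6 alkoxide formed in step 17.

**Step 12**
Reactants: 18 (2E,7S,9R,10Z)-9-[(tert-butyldimethylsilyl)oxy]-7-hydroxy-11-iodo-12-[(4-methoxybenzyl)oxy]-3-{[(4-methoxybenzyl)oxy]methyl}-7-methyl-1-[(triethylsilyl)oxy]dodeca-2,10-dien-4-yn-6-one
Product: 19 (2S)-2-{(2R,3Z)-2-[(tert-butyldimethylsilyl)oxy]-4-iodo-5-[(4-methoxybenzyl)oxy]pent-3-en-1-yl}-5-{(2Z)-1-[(4-methoxybenzyl)oxy]-4-[(triethylsilyl)oxy]but-2-en-2-yl}-2-methylfuran-3(2H)-one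
Conditions: Ph3PAuNTf2 (5 mol %), toluene, rt
Reagents that add atoms: none
Why: Gold(I)-catalysed 5-endo-dig cyclisation of a γ-hydroxy alkynone, in which O10 adds to the activated C3 and protodeauration gives the 3(2H)-furanone without touching C10.

**Step 13**
Reactants: 19 (2S)-2-{(2R,3Z)-2-[(tert-butyldimethylsilyl)oxy]-4-iodo-5-[(4-methoxybenzyl)oxy]pent-3-en-1-yl}-5-{(2Z)-1-[(4-methoxybenzyl)oxy]-4-[(triethylsilyl)oxy]but-2-en-2-yl}-2-methylfuran-3(2H)-one
Product: 20 (2S)-2-{(2R,3Z)-2-[(tert-butyldimethylsilyl)oxy]-4-iodo-5-[(4-methoxybenzyl)oxy]pent-3-en-1-yl}-5-{(2Z)-4-hydroxy-1-[(4-methoxybenzyl)oxy]but-2-en-2-yl}-2-methylfuran-3(2H)-one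
Conditions: PPTS (cat.), MeOH/CH2Cl2, 0 °C
Reagents that add atoms: none
Why: Acid-catalysed methanolysis removes a primary TES ether much faster than a secondary TBS ether and leaves the PMB ethers alone.

**Step 14**
Reactants: 20 (2S)-2-{(2R,3Z)-2-[(tert-butyldimethylsilyl)oxy]-4-iodo-5-[(4-methoxybenzyl)oxy]pent-3-en-1-yl}-5-{(2Z)-4-hydroxy-1-[(4-methoxybenzyl)oxy]but-2-en-2-yl}-2-methylfuran-3(2H)-one
Product: 21 (2S)-5-{(2Z)-4-bromo-1-[(4-methoxybenzyl)oxy]but-2-en-2-yl}-2-{(2R,3Z)-2-[(tert-butyldimethylsilyl)oxy]-4-iodo-5-[(4-methoxybenzyl)oxy]pent-3-en-1-yl}-2-methylfuran-3(2H)-one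
Conditions: CBr4, PPh3, 2,6-lutidine, CH2Cl2, −20 to 0 °C
Reagents that add atoms: carbon tetrabromide, BrC(Br)(Br)Br
Why: The Appel reaction converts the primary allylic alcohol into the C6 bromide by SN2 under neutral conditions, without allylic shift or loss of alkene geometry.

**Step 15**
Reactants: 21 (2S)-5-{(2Z)-4-bromo-1-[(4-methoxybenzyl)oxy]but-2-en-2-yl}-2-{(2R,3Z)-2-[(tert-butyldimethylsilyl)oxy]-4-iodo-5-[(4-methoxybenzyl)oxy]pent-3-en-1-yl}-2-methylfuran-3(2H)-one
Product: 22 (2S)-5-[(2Z)-4-bromo-1-hydroxybut-2-en-2-yl]-2-{(2R,3Z)-2-[(tert-butyldimethylsilyl)oxy]-5-hydroxy-4-iodopent-3-en-1-yl}-2-methylfuran-3(2H)-one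
Conditions: DDQ (2.6 equiv), CH2Cl2/pH 7 buffer, 0 °C
Reagents that add atoms: none
Why: Oxidative PMB cleavage with DDQ frees O13 and O15 in one operation under neutral conditions that the allylic bromide, the vinyl iodide and the silyl ether tolerate.

**Step 16**
Reactants: 22 (2S)-5-[(2Z)-4-bromo-1-hydroxybut-2-en-2-yl]-2-{(2R,3Z)-2-[(tert-butyldimethylsilyl)oxy]-5-hydroxy-4-iodopent-3-en-1-yl}-2-methylfuran-3(2H)-one
Product: 23 thirteen-membered ether (8R,10S): ring C1–C7, C11, C13, O, C8–C10 with oxygen between C6 and C13, bridged by the furanone oxygen (C3–O–C10); C4=C5 with C3 cis to C6; C7=C11 with C8 trans to C13 and cis to iodine; C8 OTBS, C15 OH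
Conditions: NaH (2.5 equiv), THF, 2 mM (22 by syringe pump), 0 °C to rt; AcOH
Reagents that add atoms: none
Why: Intramolecular Williamson etherification at high dilution, the established closure of thirteen-membered allylic ethers; only O13 can reach C6 because O15 sits trans to C6 on C4=C5, and the remaining C15 alkoxide protects the product against base-induced loss of that oxygen.

**Step 17**
Reactants: 23 thirteen-membered ether (8R,10S)
Product: 24 ten-membered carbocycle (6R,7S,8R,10S): C6 OH, C7 bearing the 1-iodovinyl group (C11=C13), C8 OTBS, C15 OH, furanone and Z-C4=C5 unchanged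
Conditions: LiHMDS (3 equiv), THF, −78 to −20 °C; AcOH, −78 °C
Reagents that add atoms: none
Why: LiHMDS takes first the C15–OH proton and then one C6–H (allylic, α to the ether oxygen and ε to the furanone carbonyl through C4=C5 and C2=C3), and the extended enolate undergoes a concerted suprafacial [2,3]-sigmatropic shift through a five-membered envelope (C6, O, C13, C11, C7) in which C6–C7 forms, O–C13 breaks and the π bond moves from C7=C11 to C11=C13. The closest known reactions are the [2,3]-Wittig ring contraction of thirteen-membered diallylic and allylic propargylic ethers to ten-membered germacranoid carbocycles and the enolate [2,3]-Wittig rearrangement of α-allyloxy carbonyl compounds. The ten-membered carbocycle C1–C10 (nine-membered when counted through the furanone oxygen) closes transannularly by this 13-to-10 contraction, with O, C13 and C11 leaving the ring as the C6 alkoxide and the 1-iodovinyl group. C6: the C10 stereocentre holds C9, and with it C8 and C7, on one face of the flat furanone–C4=C5–C6 anion, and the ether oxygen on C6 points away from C4 because the inward position collides with the furanone oxygen, so C7 bonds to a single face of C6 and 6R results. C7: with C8 trans to C13 on C7=C11 and C5 exo on the envelope, C8 comes to lie under H6 and H7 under C5, which is the anti O6/C8 arrangement (7S here, H6 and H7 trans as in the target lactone), whereas the endo envelope turns C8 away from C9 and cannot close the ring. The step needs deprotonation at C6 only and no loss of the C15 oxygen: C6–H is by far the most acidic C–H, O15 is carried as its lithium alkoxide and so cannot leave from the C4 position of the anion (the logic of β-oxido enolate dianions), the iodine at C11 lowers the allyl LUMO, and the hindered amide, the TBS group at O8 and the cold acetic acid quench guard against dehydroiodination and silyl migration.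

**Step 18**
Reactants: 24 ten-membered carbocycle (6R,7S,8R,10S)
Product: 25 (6R,7S,8R,10S)-8-O-TBS-15-hydroxy furanoheliangolide: trans-fused α-methylene-γ-lactone (O6–C12(=O)–C11(=C13)–C7) on the ten-membered ring
Conditions: Pd(PPh3)4 (10 mol %), CO (1 atm), Et3N, THF, 45 °C
Reagents that add atoms: carbon monoxide, [C-]#[O+]
Why: Palladium-catalysed carbonylative lactonisation of a 3-iodo homoallylic alcohol (oxidative addition at C11–I, CO insertion, capture of the acyl-palladium by O6 in a five-membered ring) is a classical entry to α-methylene-γ-butyrolactones; O8 is silylated and O15 is too remote to compete.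

**Step 19**
Reactants: 25 (6R,7S,8R,10S)-8-O-TBS-15-hydroxy furanoheliangolide
Product: 26 (6R,7R,8R,10S)-8,15-diol
Conditions: HF·pyridine, THF, 0 °C to rt
Reagents that add atoms: none
Why: Fluoride-mediated cleavage of the only silyl ether under mildly acidic conditions that the α-methylene lactone and the furanone tolerate.

**Step 20**
Reactants: 26 (6R,7R,8R,10S)-8,15-diol
Product: 27 (6R,7R,8R,10S)-15-O-TBS-8-ol
Conditions: TBSCl (1.1 equiv), imidazole, CH2Cl2, −20 to 0 °C
Reagents that add atoms: tert-butyldimethylsilyl chloride, CC(C)(C)[Si](C)(C)Cl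
Why: Selective silylation of the primary allylic C15 alcohol over the hindered secondary ring alcohol at C8.

**Step 21**
Reactants: 27 (6R,7R,8R,10S)-15-O-TBS-8-ol; 28 (R)-2-methylbutanoic acid
Product: 29 (6R,7R,8R,10S,2′R)-15-O-TBS-8-O-(2-methylbutanoyl) ester
Conditions: DCC, DMAP (cat.), CH2Cl2, 0 °C to rt
Reagents that add atoms: none
Why: Steglich esterification acylates O8 with retention at C8, and the weakly acidic α-hydrogen of the acid should keep C2′ intact.

**Step 22**
Reactants: 29 (6R,7R,8R,10S,2′R)-15-O-TBS-8-O-(2-methylbutanoyl) ester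
Product: 30 target CNP0307052.2
Conditions: HF·pyridine, pyridine, THF, 0 °C to rt
Reagents that add atoms: none
Why: Buffered HF desilylation frees the primary C15 alcohol without touching the ester, the lactone or the furanone.

**Compound list**
1 | but-2-yne-1,4-diol | OCC#CCO | starting material
2 | 4-[(4-methoxybenzyl)oxy]but-2-yn-1-ol | OCC#CCOCc1ccc(OC)cc1 | intermediate
3 | (Z)-3-iodo-4-[(4-methoxybenzyl)oxy]but-2-en-1-ol | OC/C=C(\I)COCc1ccc(OC)cc1 | intermediate
4 | (Z)-triethyl({3-iodo-4-[(4-methoxybenzyl)oxy]but-2-en-1-yl}oxy)silane | CC[Si](CC)(CC)OC/C=C(\I)COCc1ccc(OC)cc1 | intermediate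
5 | (E)-triethyl[(3-{[(4-methoxybenzyl)oxy]methyl}pent-2-en-4-yn-1-yl)oxy]silane | CC[Si](CC)(CC)OC/C=C(\C#C)COCc1ccc(OC)cc1 | intermediate
6 | prop-2-yn-1-ol | C#CCO | starting material
7 | 1-methoxy-4-[(prop-2-yn-1-yloxy)methyl]benzene | C#CCOCc1ccc(OC)cc1 | intermediate
8 | (S)-citramalic acid | C[C@](O)(CC(=O)O)C(=O)O | starting material
9 | [(4S)-2,2,4-trimethyl-5-oxo-1,3-dioxolan-4-yl]acetic acid | C[C@@]1(CC(=O)O)OC(C)(C)OC1=O | intermediate
10 | [(4S)-2,2,4-trimethyl-5-oxo-1,3-dioxolan-4-yl]acetyl chloride | C[C@@]1(CC(=O)Cl)OC(C)(C)OC1=O | intermediate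
11 | {3-[(4-methoxybenzyl)oxy]prop-1-yn-1-yl}zinc bromide | Br[Zn]C#CCOCc1ccc(OC)cc1 | intermediate
12 | (5S)-5-{5-[(4-methoxybenzyl)oxy]-2-oxopent-3-yn-1-yl}-2,2,5-trimethyl-1,3-dioxolan-4-one | C[C@@]1(CC(=O)C#CCOCc2ccc(OC)cc2)OC(C)(C)OC1=O | intermediate
13 | (5S)-5-{(3Z)-4-iodo-5-[(4-methoxybenzyl)oxy]-2-oxopent-3-en-1-yl}-2,2,5-trimethyl-1,3-dioxolan-4-one | C[C@@]1(CC(=O)/C=C(\I)COCc2ccc(OC)cc2)OC(C)(C)OC1=O | intermediate
14 | (5S)-5-{(2R,3Z)-2-hydroxy-4-iodo-5-[(4-methoxybenzyl)oxy]pent-3-en-1-yl}-2,2,5-trimethyl-1,3-dioxolan-4-one | C[C@@]1(C[C@@H](O)/C=C(\I)COCc2ccc(OC)cc2)OC(C)(C)OC1=O | intermediate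
15 | (3S,5R)-3-hydroxy-5-{(1Z)-2-iodo-3-[(4-methoxybenzyl)oxy]prop-1-en-1-yl}-3-methyloxolan-2-one | O=C1O[C@@H](/C=C(\I)COCc2ccc(OC)cc2)C[C@]1(C)O | intermediate
16 | lithium acetylide of 5 | [Li]C#C/C(COCc1ccc(OC)cc1)=C\CO[Si](CC)(CC)CC | intermediate
17 | (2E,7S,9R,10Z)-7,9-dihydroxy-11-iodo-12-[(4-methoxybenzyl)oxy]-3-{[(4-methoxybenzyl)oxy]methyl}-7-methyl-1-[(triethylsilyl)oxy]dodeca-2,10-dien-4-yn-6-one | C[C@](O)(C[C@@H](O)/C=C(\I)COCc1ccc(OC)cc1)C(=O)C#C/C(COCc1ccc(OC)cc1)=C\CO[Si](CC)(CC)CC | intermediate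
18 | 9-O-TBS ether of 17 (O8 TBS) | C[C@](O)(C[C@@H](O[Si](C)(C)C(C)(C)C)/C=C(\I)COCc1ccc(OC)cc1)C(=O)C#C/C(COCc1ccc(OC)cc1)=C\CO[Si](CC)(CC)CC | intermediate
19 | furanone with O6 TES, O8 TBS, O13 and O15 PMB, C11 iodide (2S; 2R,3Z side chain; 2Z butenyl) | C[C@@]1(C[C@@H](O[Si](C)(C)C(C)(C)C)/C=C(\I)COCc2ccc(OC)cc2)OC(=CC1=O)/C(COCc2ccc(OC)cc2)=C\CO[Si](CC)(CC)CC | intermediate
20 | C6 alcohol derived from 19 | C[C@@]1(C[C@@H](O[Si](C)(C)C(C)(C)C)/C=C(\I)COCc2ccc(OC)cc2)OC(=CC1=O)/C(COCc2ccc(OC)cc2)=C\CO | intermediate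
21 | C6 allylic bromide | C[C@@]1(C[C@@H](O[Si](C)(C)C(C)(C)C)/C=C(\I)COCc2ccc(OC)cc2)OC(=CC1=O)/C(COCc2ccc(OC)cc2)=C\CBr | intermediate
22 | C6 bromide with free C13 and C15 alcohols | C[C@@]1(C[C@@H](O[Si](C)(C)C(C)(C)C)/C=C(\I)CO)OC(=CC1=O)/C(CO)=C\CBr | intermediate
23 | thirteen-membered C6–O–C13 ether (8R,10S), C11 iodide, C8 OTBS, C15 OH | O1C/C(I)=C/[C@H](O[Si](C)(C)C(C)(C)C)C[C@]2(C)OC(=CC2=O)/C(CO)=C\C1 | intermediate
24 | ten-membered carbocycle (6R,7S,8R,10S), C6 OH, C7 1-iodovinyl, C8 OTBS, C15 OH | C=C(I)[C@@H]1[C@H](O[Si](C)(C)C(C)(C)C)C[C@]2(C)OC(=CC2=O)/C(CO)=C\[C@H]1O | intermediate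
25 | α-methylene lactone (6R,7S,8R,10S), C8 OTBS, C15 OH | C=C1C(=O)O[C@@H]2/C=C(/CO)C3=CC(=O)[C@](C)(C[C@@H](O[Si](C)(C)C(C)(C)C)[C@@H]12)O3 | intermediate
26 | 8,15-diol (6R,7R,8R,10S) | C=C1C(=O)O[C@@H]2/C=C(/CO)C3=CC(=O)[C@](C)(C[C@@H](O)[C@@H]12)O3 | intermediate
27 | 15-O-TBS-8-ol (6R,7R,8R,10S) | C=C1C(=O)O[C@@H]2/C=C(/CO[Si](C)(C)C(C)(C)C)C3=CC(=O)[C@](C)(C[C@@H](O)[C@@H]12)O3 | intermediate
28 | (R)-2-methylbutanoic acid | CC[C@@H](C)C(=O)O | starting material
29 | 15-O-TBS-8-O-[(R)-2-methylbutanoyl] ester | C=C1C(=O)O[C@@H]2/C=C(/CO[Si](C)(C)C(C)(C)C)C3=CC(=O)[C@](C)(C[C@@H](OC(=O)[C@H](C)CC)[C@@H]12)O3 | intermediate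
30 | CNP0307052.2 | C=C1C(=O)O[C@@H]2/C=C(/CO)C3=CC(=O)[C@](C)(C[C@@H](OC(=O)[C@H](C)CC)[C@@H]12)O3 | target

Total step count: 22.
Longest linear sequence: 17 steps (steps 6–22 from (S)-citramalic acid; equally steps 1–4 and 10–22 from but-2-yne-1,4-diol).

**Steps most likely to fail**

**Step 17.**
- *What may go wrong:* the strongly stabilised extended enolate may rearrange only slowly. In the transition state the C8 silyloxy group is pressed against the iodine on C11 (allylic 1,3-strain). A raised barrier would let [1,2]-shift, dehydroiodination or silyl migration compete, or would erode the diastereoselection.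
- *Fallback (sets out from 23, returns at 25):* carbonylation and C–C bond formation change places.
  - Methoxycarbonylation of the vinyl iodide (Pd(PPh3)4, CO, MeOH, Et3N) would give the C11 methyl ester of the thirteen-membered ether F1.
  - C7 is then the β-carbon of a 2-(alkoxymethyl)acrylate. The soft C6 anion (LiHMDS, or DBU) can add to it in Michael fashion and expel O13 by addition–elimination. This forms the same C6–C7 bond and the same C11=C13 methylene.
  - The ring-contracted hydroxy ester F2 would close with loss of methanol to 25.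

**Step 16.**
- *What may go wrong:* oligomerisation, and proton abstraction at the acidified C6 of the bromide in place of substitution.
- *Fallback (sets out from 15, returns at 23):* the polarity of the etherification is reversed.
  - DDQ at the lactone stage would give the primary allylic alcohol F3.
  - MsCl, collidine and LiCl in DMF would give the allylic chloride F4; the tertiary OH does not react.
  - Addition of 16 as in step 10 would give the keto diol F5, TBSCl the O8 silyl ether F6, gold(I) the furanone F7, and PPTS/MeOH the C6 alcohol F8.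
  - The leaving group then sits on C13, which is not acidified. The C6 alkoxide (NaH, 1.1 equiv, NaI cat., THF, 2 mM) would close the C15 PMB ether of the macrocycle F9.
  - DDQ then gives 23.

**Step 9 (together with step 8).**
- *What may go wrong:* Z-to-E isomerisation of the β-iodoenone by reversible iodide addition, and poor facial selectivity because both flanks of the ketone are bulky.
- *Fallback (sets out from 12, returns at 15):*
  - Noyori transfer hydrogenation of the ynone with RuCl[(R,R)-TsDPEN](p-cymene) in i-PrOH, where alkynyl/alkyl discrimination is reliable, would give the (8R)-propargylic alcohol F10.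
  - CSA would close it to the alkynyl lactone F11.
  - Excess Red-Al would reduce the lactone to the diol and, directed by the O8 aluminate, add trans across the alkyne. Iodine would then give the Z-iodo triol F12.
  - TEMPO/PhI(OAc)2 would oxidise the primary alcohol through the lactol back to lactone 15.

**Further compounds**
F1 | step 17 | C11 methyl ester of the thirteen-membered ether (8R,10S), ester cis to C8 | O1C/C(C(=O)OC)=C/[C@H](O[Si](C)(C)C(C)(C)C)C[C@]2(C)OC(=CC2=O)/C(CO)=C\C1
F2 | step 17 | ring-contracted hydroxy ester, C6 OH, C7 bearing C(=CH2)CO2Me | C=C(C(=O)OC)[C@@H]1[C@H](O[Si](C)(C)C(C)(C)C)C[C@]2(C)OC(=CC2=O)/C(CO)=C\[C@H]1O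
F3 | step 16 | (3S,5R)-3-hydroxy-5-[(1Z)-3-hydroxy-2-iodoprop-1-en-1-yl]-3-methyloxolan-2-one | O=C1O[C@@H](/C=C(\I)CO)C[C@]1(C)O
F4 | step 16 | (3S,5R)-5-[(1Z)-3-chloro-2-iodoprop-1-en-1-yl]-3-hydroxy-3-methyloxolan-2-one | O=C1O[C@@H](/C=C(\I)CCl)C[C@]1(C)O
F5 | step 16 | (2E,7S,9R,10Z)-12-chloro-7,9-dihydroxy-11-iodo-3-{[(4-methoxybenzyl)oxy]methyl}-7-methyl-1-[(triethylsilyl)oxy]dodeca-2,10-dien-4-yn-6-one | C[C@](O)(C[C@@H](O)/C=C(\I)CCl)C(=O)C#C/C(COCc1ccc(OC)cc1)=C\CO[Si](CC)(CC)CC
F6 | step 16 | 9-O-TBS ether of F5 | C[C@](O)(C[C@@H](O[Si](C)(C)C(C)(C)C)/C=C(\I)CCl)C(=O)C#C/C(COCc1ccc(OC)cc1)=C\CO[Si](CC)(CC)CC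
F7 | step 16 | furanone with C13 chloride, O6 TES, O8 TBS, O15 PMB | C[C@@]1(C[C@@H](O[Si](C)(C)C(C)(C)C)/C=C(\I)CCl)OC(=CC1=O)/C(COCc2ccc(OC)cc2)=C\CO[Si](CC)(CC)CC
F8 | step 16 | furanone with C13 chloride and free C6 alcohol | C[C@@]1(C[C@@H](O[Si](C)(C)C(C)(C)C)/C=C(\I)CCl)OC(=CC1=O)/C(COCc2ccc(OC)cc2)=C\CO
F9 | step 16 | C15 PMB ether of 23 | O1C/C(I)=C/[C@H](O[Si](C)(C)C(C)(C)C)C[C@]2(C)OC(=CC2=O)/C(COCc3ccc(OC)cc3)=C\C1
F10 | step 9 | (5S)-5-{(2R)-2-hydroxy-5-[(4-methoxybenzyl)oxy]pent-3-yn-1-yl}-2,2,5-trimethyl-1,3-dioxolan-4-one | C[C@@]1(C[C@@H](O)C#CCOCc2ccc(OC)cc2)OC(C)(C)OC1=O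
F11 | step 9 | (3S,5R)-3-hydroxy-5-{3-[(4-methoxybenzyl)oxy]prop-1-yn-1-yl}-3-methyloxolan-2-one | O=C1O[C@@H](C#CCOCc2ccc(OC)cc2)C[C@]1(C)O
F12 | step 9 | (2S,4R,5Z)-6-iodo-7-[(4-methoxybenzyl)oxy]-2-methylhept-5-ene-1,2,4-triol | C[C@@](O)(CO)C[C@@H](O)/C=C(\I)COCc1ccc(OC)cc1
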